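**Retrosynthetic overview**
- The strategy rests on the trans-3,4-disubstituted γ-butyrolactone (O1–C2(=O)–C3–C4–C5). The C4–CH2Ar bond is made from a nucleophilic benzyl carbon and the C3–CH2Ar' bond from an electrophilic one, so both are cut back to the C3=C4 bond of a butenolide whose C5 carries a removable menthyloxy acetal.
- Key disconnection (one flask): C4–C(benzylic) to a lithiated 2-aryl-1,3-dithiane (1,4-addition) and C3–CH2 to a benzylic bromide that already carries the complete threo arylglycerol β-aryl ether as a 1,3-dioxane acetonide. Afterwards the dithiane is desulfurized and C5–O(menthyl) is reduced to CH2.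
- Side chain: C7–C8 by an Evans syn-aldol of an (aryloxy)acetyl oxazolidinone with O-benzylvanillin (sets 7R,8R); the C8–O–aryl bond comes from methyl vanillate and tert-butyl bromoacetate.
- Ring order: the butenolide ring comes first (from furfural, made a single acetal epimer with (−)-menthol) and is kept to the end, opened and re-closed once when C5 is reduced. The dithiane and 1,3-dioxane rings are temporary, and the key step closes no ring.
- Last step: hydrogenolysis of the two benzyl ethers.

Key step: step 11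

Remark: lactone atoms are O1, C2(=O), C3, C4, C5 and side-chain atoms are C7 (carbinol), C8 (aryloxy carbon), C9 (CH2OH); BnV = 4-benzyloxy-3-methoxyphenyl, Men = l-menthyl, SCBn = 4-{[(4R,5R)-4-BnV-2,2-dimethyl-1,3-dioxan-5-yl]oxy}-3-methoxybenzyl; O-metal and O-boron species that differ from a product only by aqueous work-up are not numbered; the (5R) epimer of 6 is assumed to be the one that crystallizes.

**Route**

Step 1
Reactants: 1 furfural
Product: 3 5-hydroxy-2(5H)-furanone (racemic), via furfural 2,5-endoperoxide 2 (not isolated)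
Conditions: O2, hν (visible), rose bengal (cat.), MeOH, rt
Reagents that add atoms: dioxygen (O=O)
Why: Sensitized singlet-oxygen [4+2] cycloaddition across C2/C5 of the furan (furan photooxygenation) gives endoperoxide 2, which methanol should fragment at the formyl group, with loss of methyl formate, to the hydroxybutenolide.

Step 2
Reactants: 3 5-hydroxy-2(5H)-furanone; 4 (−)-menthol
Product: 6 (5R)-5-(l-menthyloxy)-2(5H)-furanone, via C5-epimeric menthyl acetal mixture 5 (not isolated)
Conditions: CSA (cat.), toluene, reflux, Dean–Stark; crystallization from petroleum ether, −20 °C; mother liquor re-equilibrated with TsOH (cat.) and crystallized again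
Reagents that add atoms: none
Why: Acid-catalysed acetalization of the cyclic hemiacylal gives both C5 epimers, which interconvert under acid while the (5R) epimer crystallizes, so C5 is set by crystallization-induced diastereomer transformation under control of the menthyl group.

Step 3
Reactants: 7 4-benzyloxy-3-methoxybenzaldehyde
Product: 8 2-(4-benzyloxy-3-methoxyphenyl)-1,3-dithiane
Conditions: HS(CH2)3SH, BF3·OEt2 (cat.), CH2Cl2, 0 °C → rt
Reagents that add atoms: propane-1,3-dithiol (SCCCS)
Why: Lewis-acid-catalysed dithioacetalization of an aromatic aldehyde, to which the benzyl ether is inert.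

Step 4
Reactants: 9 methyl vanillate
Product: 10 methyl 4-(2-tert-butoxy-2-oxoethoxy)-3-methoxybenzoate
Conditions: BrCH2CO2tBu, K2CO3, DMF, rt
Reagents that add atoms: tert-butyl bromoacetate (CC(C)(C)OC(=O)CBr)
Why: Williamson ether synthesis, the phenoxide displacing bromide from the activated α-bromo ester by SN2.

Step 5
Reactants: 10 methyl 4-(2-tert-butoxy-2-oxoethoxy)-3-methoxybenzoate
Product: 11 [2-methoxy-4-(methoxycarbonyl)phenoxy]acetic acid
Conditions: TFA, CH2Cl2, rt
Reagents that add atoms: none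
Why: Acidolysis of the tert-butyl ester (loss of isobutene) leaves the methyl benzoate and the aryl ethers untouched.

Step 6
Reactants: 11 [2-methoxy-4-(methoxycarbonyl)phenoxy]acetic acid; 12 (S)-4-benzyl-2-oxazolidinone
Product: 14 (S)-4-benzyl-3-{[2-methoxy-4-(methoxycarbonyl)phenoxy]acetyl}oxazolidin-2-one, via mixed pivalic anhydride 13 (not isolated)
Conditions: PivCl, Et3N, THF, −20 °C; then 12, LiCl, −20 °C → rt
Reagents that add atoms: none
Why: Mixed-anhydride N-acylation of the oxazolidinone, which attacks the unhindered aryloxyacetyl carbonyl and not the pivaloyl carbonyl.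

Step 7
Reactants: 14 (S)-4-benzyl-3-{[2-methoxy-4-(methoxycarbonyl)phenoxy]acetyl}oxazolidin-2-one; 7 4-benzyloxy-3-methoxybenzaldehyde
Product: 16 (4S)-4-benzyl-3-{(2S,3R)-3-(4-benzyloxy-3-methoxyphenyl)-3-hydroxy-2-[2-methoxy-4-(methoxycarbonyl)phenoxy]propanoyl}oxazolidin-2-one, via Z-dibutylboron enolate 15 (not isolated)
Conditions: Bu2BOTf, iPr2NEt, CH2Cl2, −78 → 0 °C; 7, −78 → 0 °C; pH 7 buffer, MeOH, 30% H2O2, 0 °C
Reagents that add atoms: none
Why: Evans syn-aldol, in which the (Z)-boron enolate should react through a chair Zimmerman–Traxler transition state on the face away from the benzyl group of the (S)-auxiliary to give the 2,3-syn adduct, setting C7 (R) and C8 in the threo relationship.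

Step 8
Reactants: 16 the syn-aldol imide
Product: 17 (1R,2R)-1-(4-benzyloxy-3-methoxyphenyl)-2-[4-(hydroxymethyl)-2-methoxyphenoxy]propane-1,3-diol (threo triol)
Conditions: LiBH4, MeOH, THF, 0 → 50 °C
Reagents that add atoms: none
Why: Borohydride reductive cleavage of the exocyclic imide carbonyl and reduction of the methyl benzoate touch no stereocentre (the C8 descriptor changes from S to R only through the change of priorities).

Step 9
Reactants: 17 the threo triol
Product: 18 (4-{[(4R,5R)-4-(4-benzyloxy-3-methoxyphenyl)-2,2-dimethyl-1,3-dioxan-5-yl]oxy}-3-methoxyphenyl)methanol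
Conditions: Me2C(OMe)2, PPTS (cat.), acetone, rt; Et3N quench
Reagents that add atoms: 2,2-dimethoxypropane (COC(C)(C)OC)
Why: Acid-catalysed ketalization, in which only the C7/C9 1,3-diol can close a cyclic ketal (a 1,3-dioxane with aryl and aryloxy groups cis), so the lone benzylic CH2OH stays free.

Step 10
Reactants: 18 the acetonide benzylic alcohol
Product: 19 (4R,5R)-4-(4-benzyloxy-3-methoxyphenyl)-5-[4-(bromomethyl)-2-methoxyphenoxy]-2,2-dimethyl-1,3-dioxane
Conditions: CBr4, PPh3, CH2Cl2, 0 °C; used at once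
Reagents that add atoms: carbon tetrabromide (BrC(Br)(Br)Br)
Why: Appel reaction, which converts the primary benzylic alcohol into the bromide under neutral conditions that spare the acetonide.

Step 11
Reactants: 8 2-(4-benzyloxy-3-methoxyphenyl)-1,3-dithiane; 6 (5R)-5-(l-menthyloxy)-2(5H)-furanone; 19 the side-chain benzylic bromide
Product: 22 (3R,4R,5R)-3-(SCBn)-4-[2-(4-benzyloxy-3-methoxyphenyl)-1,3-dithian-2-yl]-5-(l-menthyloxy)dihydrofuran-2(3H)-one, via 2-lithio-2-aryl-1,3-dithiane 20 (not isolated), via lithium lactone enolate 21 (not isolated)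
Conditions: 8, n-BuLi, THF, −78 → −20 °C; then 6, THF, −90 °C; then 19, DMPU, −78 °C → rt
Reagents that add atoms: none
Why: n-BuLi removes the C2 proton of 8 to give the sulfur-stabilized benzylic carbanion 20 (a benzyl anion equivalent), which adds in Michael fashion to C4 of butenolide 6; the resulting lithium enolate 21 is then alkylated at C3 by SN2 displacement of the benzylic bromide 19, so both benzylic C–C bonds on the lactone form in one flask and no ring is closed. The closest known reaction type is the tandem conjugate addition–enolate alkylation of lithiated 2-aryl-1,3-dithianes on 5-alkoxy-2(5H)-furanones with benzyl halides. C4 is set by the (5R)-menthyloxy acetal, the nucleophile attacking the butenolide face anti to the C5 alkoxy group. C3 is set by the new, very bulky C4 dithianyl group, the electrophile entering anti to it, so the 3,4-trans (and 4,5-trans) lactone should result. The step needs 1,4- over 1,2-addition, which the soft, delocalized and hindered 2-aryl dithiane anion secures, and C-monoalkylation of the enolate, which the high SN2 reactivity of the electron-rich benzylic bromide and DMPU as cosolvent favour, while the acetonide, benzyl ethers and aryl ethers of 19 offer no acidic or electrophilic site.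

Step 12
Reactants: 22 the dithianyl lactone acetal
Product: 23 (3R,4R,5R)-3-(SCBn)-4-(4-benzyloxy-3-methoxybenzyl)-5-(l-menthyloxy)dihydrofuran-2(3H)-one
Conditions: NiCl2·6H2O, NaBH4, MeOH/THF, 0 °C
Reagents that add atoms: none
Why: Nickel boride (Ni2B) formed in situ cleaves both benzylic C–S bonds by reductive desulfurization, turning the dithiane carbon into the C4 benzylic CH2 without touching the benzyl ethers, the acetonide or the ring stereocentres.

Step 13
Reactants: 23 the dibenzyl lactone acetal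
Product: 27 (3R,4R)-4-(4-benzyloxy-3-methoxybenzyl)-3-{4-[(1R,2R)-1-(4-benzyloxy-3-methoxyphenyl)-1,3-dihydroxypropan-2-yl]oxy-3-methoxybenzyl}dihydrofuran-2(3H)-one, via potassium aldehyde carboxylate 24 (not isolated), via potassium hydroxy carboxylate 25 (not isolated), via acetonide lactone 26 (not isolated)
Conditions: KOH, NaBH4, EtOH/H2O, rt; then 2 M HCl, THF, 0 °C → rt
Reagents that add atoms: none
Why: Hydroxide opens the lactone acyl acetal and the hemiacetal expels mentholate to unveil the C5 aldehyde, which NaBH4 in the same solution should reduce before enolization at C4 can compete; acidification then closes the γ-lactone by 5-exo-trig acyl substitution and hydrolyses the 1,3-dioxane ketal (saponification–reduction–lactonization with ketal hydrolysis), leaving C3, C4, C7 and C8 unchanged.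

Step 14
Reactants: 27 the di-O-benzyl lactone diol
Product: 28 target CNP0305334.1
Conditions: H2 (1 atm), 10% Pd/C, EtOAc/EtOH, rt
Reagents that add atoms: none
Why: Heterogeneous palladium-catalysed hydrogenolysis cleaves the two aryl benzyl ethers, which should react much faster at 1 atm in a neutral solvent than the secondary C7 carbinol, the alkyl aryl ether or the lactone.

**Compound list**
1 | furfural | O=Cc1ccco1 | starting material
2 | furfural 2,5-endoperoxide | O=CC12C=CC(OO1)O2 | intermediate
3 | 5-hydroxy-2(5H)-furanone (racemic) | O=C1C=CC(O)O1 | intermediate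
4 | (−)-menthol, (1R,2S,5R) | CC(C)[C@@H]1CC[C@@H](C)C[C@H]1O | starting material
5 | 5-(l-menthyloxy)-2(5H)-furanone, C5 epimer mixture | O=C1C=CC(O[C@@H]2C[C@H](C)CC[C@H]2C(C)C)O1 | intermediate
6 | (5R)-5-(l-menthyloxy)-2(5H)-furanone | O=C1C=C[C@H](O[C@@H]2C[C@H](C)CC[C@H]2C(C)C)O1 | intermediate
7 | 4-benzyloxy-3-methoxybenzaldehyde | COc1cc(C=O)ccc1OCc1ccccc1 | starting material
8 | 2-(4-benzyloxy-3-methoxyphenyl)-1,3-dithiane | COc1cc(C2SCCCS2)ccc1OCc1ccccc1 | intermediate
9 | methyl vanillate | COC(=O)c1ccc(O)c(OC)c1 | starting material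
10 | methyl 4-(2-tert-butoxy-2-oxoethoxy)-3-methoxybenzoate | COC(=O)c1ccc(OCC(=O)OC(C)(C)C)c(OC)c1 | intermediate
11 | [2-methoxy-4-(methoxycarbonyl)phenoxy]acetic acid | COC(=O)c1ccc(OCC(=O)O)c(OC)c1 | intermediate
12 | (S)-4-benzyl-2-oxazolidinone | O=C1OC[C@H](Cc2ccccc2)N1 | starting material
13 | mixed pivalic anhydride of 11 | COC(=O)c1ccc(OCC(=O)OC(=O)C(C)(C)C)c(OC)c1 | intermediate
14 | (S)-4-benzyl-3-{[2-methoxy-4-(methoxycarbonyl)phenoxy]acetyl}oxazolidin-2-one | COC(=O)c1ccc(OCC(=O)N2C(=O)OC[C@@H]2Cc2ccccc2)c(OC)c1 | intermediate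
15 | (Z)-dibutylboron enolate of 14 | CCCCB(CCCC)O/C(=C\Oc1ccc(C(=O)OC)cc1OC)N1C(=O)OC[C@@H]1Cc1ccccc1 | intermediate
16 | (4S)-4-benzyl-3-{(2S,3R)-3-(4-benzyloxy-3-methoxyphenyl)-3-hydroxy-2-[2-methoxy-4-(methoxycarbonyl)phenoxy]propanoyl}oxazolidin-2-one | COC(=O)c1ccc(O[C@@H]([C@H](O)c2ccc(OCc3ccccc3)c(OC)c2)C(=O)N2C(=O)OC[C@@H]2Cc2ccccc2)c(OC)c1 | intermediate
17 | (1R,2R)-1-(4-benzyloxy-3-methoxyphenyl)-2-[4-(hydroxymethyl)-2-methoxyphenoxy]propane-1,3-diol | OCc1ccc(O[C@H](CO)[C@H](O)c2ccc(OCc3ccccc3)c(OC)c2)c(OC)c1 | intermediate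
18 | (4-{[(4R,5R)-4-(4-benzyloxy-3-methoxyphenyl)-2,2-dimethyl-1,3-dioxan-5-yl]oxy}-3-methoxyphenyl)methanol | OCc1ccc(O[C@@H]2COC(C)(C)O[C@@H]2c2ccc(OCc3ccccc3)c(OC)c2)c(OC)c1 | intermediate
19 | (4R,5R)-4-(4-benzyloxy-3-methoxyphenyl)-5-[4-(bromomethyl)-2-methoxyphenoxy]-2,2-dimethyl-1,3-dioxane | BrCc1ccc(O[C@@H]2COC(C)(C)O[C@@H]2c2ccc(OCc3ccccc3)c(OC)c2)c(OC)c1 | intermediate
20 | 2-lithio-2-(4-benzyloxy-3-methoxyphenyl)-1,3-dithiane | [Li]C1(c2ccc(OCc3ccccc3)c(OC)c2)SCCCS1 | intermediate
21 | lithium enolate of (4R,5R)-4-[2-(4-benzyloxy-3-methoxyphenyl)-1,3-dithian-2-yl]-5-(l-menthyloxy)dihydrofuran-2(3H)-one | COc1cc(C2(SCCCS2)[C@@H]3C=C(O[Li])O[C@H]3O[C@@H]3C[C@H](C)CC[C@H]3C(C)C)ccc1OCc1ccccc1 | intermediate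
22 | (3R,4R,5R)-3-(SCBn)-4-[2-(4-benzyloxy-3-methoxyphenyl)-1,3-dithian-2-yl]-5-(l-menthyloxy)dihydrofuran-2(3H)-one | COc1cc(C2(SCCCS2)[C@H]2[C@H](O[C@@H]3C[C@H](C)CC[C@H]3C(C)C)OC(=O)[C@@H]2Cc2ccc(O[C@@H]3COC(C)(C)O[C@@H]3c3ccc(OCc4ccccc4)c(OC)c3)c(OC)c2)ccc1OCc1ccccc1 | intermediate
23 | (3R,4R,5R)-3-(SCBn)-4-(4-benzyloxy-3-methoxybenzyl)-5-(l-menthyloxy)dihydrofuran-2(3H)-one | COc1cc(C[C@H]2[C@H](O[C@@H]3C[C@H](C)CC[C@H]3C(C)C)OC(=O)[C@@H]2Cc2ccc(O[C@@H]3COC(C)(C)O[C@@H]3c3ccc(OCc4ccccc4)c(OC)c3)c(OC)c2)ccc1OCc1ccccc1 | intermediate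
24 | potassium (2R,3R)-3-(4-benzyloxy-3-methoxybenzyl)-4-oxo-2-(SCBn)butanoate | COc1cc(C[C@@H](C=O)[C@@H](Cc2ccc(O[C@@H]3COC(C)(C)O[C@@H]3c3ccc(OCc4ccccc4)c(OC)c3)c(OC)c2)C(=O)[O-])ccc1OCc1ccccc1.[K+] | intermediate
25 | potassium (2R,3R)-3-(4-benzyloxy-3-methoxybenzyl)-4-hydroxy-2-(SCBn)butanoate | COc1cc(C[C@@H](CO)[C@@H](Cc2ccc(O[C@@H]3COC(C)(C)O[C@@H]3c3ccc(OCc4ccccc4)c(OC)c3)c(OC)c2)C(=O)[O-])ccc1OCc1ccccc1.[K+] | intermediate
26 | (3R,4R)-4-(4-benzyloxy-3-methoxybenzyl)-3-(SCBn)dihydrofuran-2(3H)-one | COc1cc(C[C@H]2COC(=O)[C@@H]2Cc2ccc(O[C@@H]3COC(C)(C)O[C@@H]3c3ccc(OCc4ccccc4)c(OC)c3)c(OC)c2)ccc1OCc1ccccc1 | intermediate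
27 | (3R,4R)-4-(4-benzyloxy-3-methoxybenzyl)-3-{4-[(1R,2R)-1-(4-benzyloxy-3-methoxyphenyl)-1,3-dihydroxypropan-2-yl]oxy-3-methoxybenzyl}dihydrofuran-2(3H)-one | COc1cc(C[C@H]2COC(=O)[C@@H]2Cc2ccc(O[C@H](CO)[C@H](O)c3ccc(OCc4ccccc4)c(OC)c3)c(OC)c2)ccc1OCc1ccccc1 | intermediate
28 | CNP0305334.1, (3R,4R)-4-(4-hydroxy-3-methoxybenzyl)-3-{4-[(1R,2R)-1,3-dihydroxy-1-(4-hydroxy-3-methoxyphenyl)propan-2-yl]oxy-3-methoxybenzyl}dihydrofuran-2(3H)-one | COc1cc(C[C@H]2COC(=O)[C@@H]2Cc2ccc(O[C@H](CO)[C@H](O)c3ccc(O)c(OC)c3)c(OC)c2)ccc1O | target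

**Step count**
Total: 14 steps. Longest linear sequence: 11 steps (steps 4–14, from methyl vanillate 9 to 28).

**Steps most likely to fail**

Step 11. The enolate formed by the conjugate addition may be protonated or may fail to capture the labile, electron-rich bromide before it decomposes, so that alkylation is incomplete; competing 1,2-addition would add to the loss. The fallback separates the two bond formations. It sets out from 8 and 6: the conjugate addition is run as before but quenched with NH4Cl at −78 °C, which should give the 3-unsubstituted conjugate adduct F1 with the same anti selectivity at C4. F1, used in excess over the bromide, is then deprotonated with LiN(iPr)2 in THF/DMPU at −78 °C and alkylated with 19 (Bu4NI cat.), again anti to the dithianyl group. The fallback comes back to the route at 22.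

Step 7. Enolization may be incomplete, or the syn selectivity eroded, if the ortho-methoxy and aryloxy oxygens bind boron; retro-aldol cleavage on work-up is also possible. The fallback sets the two centres by reduction instead of by C–C bond formation, and sets out from 10. Commercial 4-benzyloxy-3-methoxybenzoic acid is activated with carbonyldiimidazole to the acyl imidazolide F2, which acylates the lithium enolate of 10 (LiN(SiMe3)2, 2 equiv, THF, −78 °C) to the racemic β-keto ester F3. Asymmetric transfer hydrogenation with dynamic kinetic resolution (RuCl(p-cymene)[(S,S)-TsDPEN], HCO2H/Et3N) should then give the syn hydroxy ester F4. The (3R) sense is the one expected from the usual aryl ketone model, and the (R,R) complex would be used if the opposite sense were found. LiAlH4 (THF, 0 °C) reduces both esters of F4, and the fallback comes back to the route at 17.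

Step 13. In the acid stage the electron-rich benzylic C7–O bond may ionize, with loss of threo purity, or ring closure may be incomplete while the ketal is being hydrolysed. The fallback avoids strong aqueous acid and sets out from 23. After the same KOH/NaBH4 treatment the solution is brought to pH 5 with NaH2PO4 and extracted, which should give the free hydroxy acid F5 with the acetonide intact. F5 is lactonized under neutral dehydrating conditions (EDC·HCl, DMAP, CH2Cl2) to 26, now isolated. The ketal is then removed by transketalization (PPTS, MeOH, rt), and the fallback comes back to the route at 27.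

**Further compounds**
F1 | step 11 | (4R,5R)-4-[2-(4-benzyloxy-3-methoxyphenyl)-1,3-dithian-2-yl]-5-(l-menthyloxy)dihydrofuran-2(3H)-one | COc1cc(C2(SCCCS2)[C@@H]3CC(=O)O[C@H]3O[C@@H]3C[C@H](C)CC[C@H]3C(C)C)ccc1OCc1ccccc1
F2 | step 7 | 1-(4-benzyloxy-3-methoxybenzoyl)imidazole | COc1cc(C(=O)n2ccnc2)ccc1OCc1ccccc1
F3 | step 7 | tert-butyl 3-(4-benzyloxy-3-methoxyphenyl)-2-[2-methoxy-4-(methoxycarbonyl)phenoxy]-3-oxopropanoate (racemic) | COC(=O)c1ccc(OC(C(=O)c2ccc(OCc3ccccc3)c(OC)c2)C(=O)OC(C)(C)C)c(OC)c1
F4 | step 7 | tert-butyl (2S,3R)-3-(4-benzyloxy-3-methoxyphenyl)-3-hydroxy-2-[2-methoxy-4-(methoxycarbonyl)phenoxy]propanoate | COC(=O)c1ccc(O[C@@H]([C@H](O)c2ccc(OCc3ccccc3)c(OC)c2)C(=O)OC(C)(C)C)c(OC)c1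
F5 | step 13 | (2R,3R)-3-(4-benzyloxy-3-methoxybenzyl)-4-hydroxy-2-(SCBn)butanoic acid | COc1cc(C[C@@H](CO)[C@@H](Cc2ccc(O[C@@H]3COC(C)(C)O[C@@H]3c3ccc(OCc4ccccc4)c(OC)c3)c(OC)c2)C(=O)O)ccc1OCc1ccccc1
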